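**Retrosynthetic overview**
- The side chain is numbered from the coumarin OCH2 (C1) to the terminal methylene (C8). C6 carries the OOH, lies between C5H2 and the C7=C8 isopropenyl group, and is 1,3-anti to the C4 carbinol. The target therefore corresponds to a (4S,6R) 1,3-syn diol in which only the C6 oxygen is exchanged for OO with inversion.
- Last strategic bond: C6–OO, by SN2 displacement of a (6R) allylic mesylate with the anion of 2-methoxyprop-2-yl hydroperoxide, in place of a singlet-oxygen ene reaction.
- C6 carbinol from catalyst-controlled reduction of an isopropenyl ketone. C4–C5 from an Ipc-boron aldol of methyl isopropenyl ketone with an (E)-enal.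
- The enal comes from allylic oxidation of a prenyl ether. The O–C1 bond comes from a Mitsunobu etherification of 4-hydroxy-5-methylcoumarin.
- Ring order: the benzene ring is bought; the only ring made is the pyranone ring of the coumarin, closed in the first step.

Key step: step 10

Assumption: the enol borinate made with (+)-Ipc2BCl is taken to add to the Si face of the enal (the sense expected for methyl ketones, opposite to that of Z-enolates); if the sense proves the reverse, (−)-Ipc2BCl is used and nothing else changes.

**Step 1**
Reactants: 1 2'-hydroxy-6'-methylacetophenone; 2 diethyl carbonate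
Product: 4 4-hydroxy-5-methylcoumarin, via beta-keto ester 3 (not isolated)
Conditions: NaH (4 equiv), toluene, 110 °C; then H2O, aq. HCl to pH 2
Reagents that add atoms: none
Why: Claisen-type C-acylation of the ketone enolate by the carbonate gives the beta-keto ester, whose phenoxide lactonises with loss of ethoxide to close the pyranone ring (standard 4-hydroxycoumarin synthesis).

**Step 2**
Reactants: 4 4-hydroxy-5-methylcoumarin; 5 prenol (3-methylbut-2-en-1-ol)
Product: 6 5-methyl-4-(3-methylbut-2-en-1-yloxy)coumarin
Conditions: PPh3, DIAD, THF, 0 °C to rt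
Reagents that add atoms: none
Why: Mitsunobu etherification, for which the acidic 4-hydroxyl (a vinylogous carboxylic acid) is a suitable pronucleophile; it should favour O-alkylation at the primary carbon over C3-alkylation, and the low temperature avoids Claisen rearrangement of the allyl ether.

**Step 3**
Reactants: 6 5-methyl-4-(3-methylbut-2-en-1-yloxy)coumarin
Product: 7 4-{[(2E)-4-hydroxy-3-methylbut-2-en-1-yl]oxy}-5-methylcoumarin
Conditions: SeO2 (0.5 equiv), t-BuOOH (3 equiv), salicylic acid (0.1 equiv), CH2Cl2, rt
Reagents that add atoms: selenium dioxide O=[Se]=O (transfers the oxygen; regenerated by tert-butyl hydroperoxide CC(C)(C)OO, the stoichiometric oxygen source)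
Why: Catalytic SeO2 allylic oxidation (ene reaction, then [2,3]-sigmatropic shift) attacks the methyl group trans to the chain at the more substituted alkene carbon, which fixes the (E)-C2=C3 geometry; any enal formed by over-oxidation is the product of step 4 and is carried along.

**Step 4**
Reactants: 7 4-{[(2E)-4-hydroxy-3-methylbut-2-en-1-yl]oxy}-5-methylcoumarin
Product: 8 (2E)-2-methyl-4-[(5-methyl-2-oxo-2H-chromen-4-yl)oxy]but-2-enal
Conditions: MnO2 (activated, excess), CH2Cl2, rt
Reagents that add atoms: none
Why: Selective heterogeneous oxidation of a primary allylic alcohol to the enal under neutral conditions, which should leave the alkene geometry and the allyl ether untouched.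

**Step 5**
Reactants: 8 (2E)-2-methyl-4-[(5-methyl-2-oxo-2H-chromen-4-yl)oxy]but-2-enal; 9 3-methylbut-3-en-2-one (methyl isopropenyl ketone)
Product: 11 4-{[(2E,4S)-4-hydroxy-3,7-dimethyl-6-oxoocta-2,7-dien-1-yl]oxy}-5-methylcoumarin, via boron dienolate 10 (not isolated)
Conditions: 9, (+)-Ipc2BCl (1.4 equiv), Et3N, Et2O, 0 °C; then 8 in CH2Cl2, −78 to −20 °C; MeOH/pH 7 buffer, no peroxide, SiO2
Reagents that add atoms: none
Why: Diisopinocampheylboron-mediated aldol of a methyl ketone forms C4–C5, the Ipc ligands directing the dienolate to the Si face of the aldehyde so that C4 is set as S; selectivity is expected to be moderate, and the minor antipode becomes a separable diastereomer after step 7; the peroxide-free work-up protects the isopropenyl ketone from nucleophilic epoxidation.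

**Step 6**
Reactants: 11 4-{[(2E,4S)-4-hydroxy-3,7-dimethyl-6-oxoocta-2,7-dien-1-yl]oxy}-5-methylcoumarin
Product: 12 4-{[(2E,4S)-4-(tert-butyldimethylsilyloxy)-3,7-dimethyl-6-oxoocta-2,7-dien-1-yl]oxy}-5-methylcoumarin
Conditions: TBSOTf, 2,6-lutidine, CH2Cl2, −78 °C
Reagents that add atoms: tert-butyldimethylsilyl triflate CC(C)(C)[Si](C)(C)OS(=O)(=O)C(F)(F)F
Why: Silylation of the secondary allylic hydroxyl with a silyl triflate and a hindered base is fast at low temperature, so retro-aldol cleavage and dehydration of the beta-hydroxy enone should not compete.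

**Step 7**
Reactants: 12 4-{[(2E,4S)-4-(tert-butyldimethylsilyloxy)-3,7-dimethyl-6-oxoocta-2,7-dien-1-yl]oxy}-5-methylcoumarin
Product: 13 4-{[(2E,4S,6R)-4-(tert-butyldimethylsilyloxy)-6-hydroxy-3,7-dimethylocta-2,7-dien-1-yl]oxy}-5-methylcoumarin
Conditions: (S)-2-methyl-CBS-oxazaborolidine (0.2–0.5 equiv), catecholborane, toluene, −78 °C; MeOH quench
Reagents that add atoms: none
Why: Corey–Bakshi–Shibata reduction in which the isopropenyl group acts as the large substituent and the CH2 arm as the small one, so the (S)-catalyst should deliver hydride to give the (6R) carbinol (1,3-syn to C4) under catalyst control; catecholborane at −78 °C should spare the alkenes and the lactone.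

**Step 8**
Reactants: 14 hydrogen peroxide; 15 2-methoxypropene
Product: 16 2-methoxyprop-2-yl hydroperoxide
Conditions: anhydrous ethereal H2O2 (5 equiv), PPTS (1 mol%), Et2O, −20 to 0 °C; NaHCO3 wash; kept as a cold titrated solution, never concentrated
Reagents that add atoms: none
Why: Acid-catalysed Markovnikov addition of the peroxide O–H across the enol ether via the 2-methoxyprop-2-yl cation (perketalisation); the excess of hydrogen peroxide suppresses the double adduct.

**Step 9**
Reactants: 13 4-{[(2E,4S,6R)-4-(tert-butyldimethylsilyloxy)-6-hydroxy-3,7-dimethylocta-2,7-dien-1-yl]oxy}-5-methylcoumarin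
Product: 17 (6R)-methanesulfonate of 13
Conditions: Ms2O, Et3N, CH2Cl2, −40 °C; cold NaHCO3 work-up; used crude at once
Reagents that add atoms: methanesulfonic anhydride CS(=O)(=O)OS(C)(=O)=O
Why: O-sulfonylation breaks no bond at C6, so the (6R) configuration is retained; the anhydride keeps chloride out of the flask and the low temperature should hold back ionisation and allylic transposition of the labile sulfonate.

**Step 10**
Reactants: 17 (6R)-methanesulfonate of 13; 16 2-methoxyprop-2-yl hydroperoxide
Product: 18 4-{[(2E,4S,6S)-4-(tert-butyldimethylsilyloxy)-6-[(2-methoxypropan-2-yl)peroxy]-3,7-dimethylocta-2,7-dien-1-yl]oxy}-5-methylcoumarin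
Conditions: 16 (3 equiv), Cs2CO3 (3 equiv), DMF, −20 to 0 °C, argon, dark
Reagents that add atoms: none
Why: Proposed new method: the caesium peroxide anion formed from 16, an alpha-effect oxygen nucleophile of low basicity, should attack C6 anti to the departing mesylate in one bimolecular step, forming the C6–OO bond with inversion and turning the (6R) centre fixed in step 7 into (6S), 1,3-anti to C4. The closest known reaction type is the alkylation of monoperoxyketal or hydroperoxide anions by sulfonates and halides under caesium base in DMF, which inverts saturated secondary centres and leaves primary allylic systems untransposed; a secondary sulfonate bearing an isopropenyl group has not been used. No ring closes, and the only new stereocentre, C6, is controlled by the substrate through backside displacement. The step needs attack at C6 and not at the C8 methylene (SN2'), no E2 loss to the C5=C6 diene and no ionisation; the hard and weakly basic nucleophile, the non-ionising dipolar aprotic medium at low temperature and the moderate nucleofugality of mesylate bias it towards direct substitution, which the adjacent C7=C8 pi bond accelerates. The silyl ether on the C4 oxygen blocks oxetane closure onto C6, the 4-alkoxycoumarin is too electron-rich at C4 for peroxide conjugate addition, and the ketal cap on the peroxide excludes a second alkylation to a dialkyl peroxide.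

**Step 11**
Reactants: 18 4-{[(2E,4S,6S)-4-(tert-butyldimethylsilyloxy)-6-[(2-methoxypropan-2-yl)peroxy]-3,7-dimethylocta-2,7-dien-1-yl]oxy}-5-methylcoumarin
Product: 19 4-{[(2E,4S,6S)-4-(tert-butyldimethylsilyloxy)-6-hydroperoxy-3,7-dimethylocta-2,7-dien-1-yl]oxy}-5-methylcoumarin
Conditions: AcOH/THF/H2O (4:2:1), 0 °C to rt
Reagents that add atoms: none
Why: Acid-catalysed hydrolysis of the peroxyketal through the 2-methoxyprop-2-yl cation releases the hydroperoxide without breaking the O–O or the C6–O bond; the secondary silyl ether should largely survive, and any that is lost gives the target directly.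

**Step 12**
Reactants: 19 4-{[(2E,4S,6S)-4-(tert-butyldimethylsilyloxy)-6-hydroperoxy-3,7-dimethylocta-2,7-dien-1-yl]oxy}-5-methylcoumarin
Product: 20 4-{[(2E,4S,6S)-6-hydroperoxy-4-hydroxy-3,7-dimethylocta-2,7-dien-1-yl]oxy}-5-methylcoumarin (CNP0307284.1)
Conditions: HF·pyridine, pyridine, THF, 0 °C to rt
Reagents that add atoms: none
Why: Fluoride desilylation under buffered, weakly acidic conditions removes the TBS group without exposing the secondary allylic hydroperoxide to strong base, which could trigger Kornblum–DeLaMare fragmentation; neither stereocentre is touched.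

**Compound list**
1 | 2'-hydroxy-6'-methylacetophenone | CC(=O)c1c(C)cccc1O | starting material
2 | diethyl carbonate | CCOC(=O)OCC | starting material
3 | ethyl 3-(2-hydroxy-6-methylphenyl)-3-oxopropanoate (beta-keto ester, sodium salt in the flask) | CCOC(=O)CC(=O)c1c(C)cccc1O | intermediate
4 | 4-hydroxy-5-methylcoumarin | Oc1cc(=O)oc2cccc(C)c12 | intermediate
5 | prenol (3-methylbut-2-en-1-ol) | CC(C)=CCO | starting material
6 | 5-methyl-4-(3-methylbut-2-en-1-yloxy)coumarin | CC(C)=CCOc1cc(=O)oc2cccc(C)c12 | intermediate
7 | 4-{[(2E)-4-hydroxy-3-methylbut-2-en-1-yl]oxy}-5-methylcoumarin | OC/C(C)=C/COc1cc(=O)oc2cccc(C)c12 | intermediate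
8 | (2E)-2-methyl-4-[(5-methyl-2-oxo-2H-chromen-4-yl)oxy]but-2-enal | O=C/C(C)=C/COc1cc(=O)oc2cccc(C)c12 | intermediate
9 | 3-methylbut-3-en-2-one (methyl isopropenyl ketone) | CC(=O)C(C)=C | starting material
10 | 3-methylbuta-1,3-dien-2-yl (+)-diisopinocampheylborinate (boron dienolate) | C=C(C)C(=C)OB([C@H]1C[C@H]2C[C@@H]([C@@H]1C)C2(C)C)[C@H]1C[C@H]2C[C@@H]([C@@H]1C)C2(C)C | intermediate
11 | 4-{[(2E,4S)-4-hydroxy-3,7-dimethyl-6-oxoocta-2,7-dien-1-yl]oxy}-5-methylcoumarin | C=C(C)C(=O)C[C@H](O)/C(C)=C/COc1cc(=O)oc2cccc(C)c12 | intermediate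
12 | 4-{[(2E,4S)-4-(tert-butyldimethylsilyloxy)-3,7-dimethyl-6-oxoocta-2,7-dien-1-yl]oxy}-5-methylcoumarin | C=C(C)C(=O)C[C@H](O[Si](C)(C)C(C)(C)C)/C(C)=C/COc1cc(=O)oc2cccc(C)c12 | intermediate
13 | 4-{[(2E,4S,6R)-4-(tert-butyldimethylsilyloxy)-6-hydroxy-3,7-dimethylocta-2,7-dien-1-yl]oxy}-5-methylcoumarin | C=C(C)[C@H](O)C[C@H](O[Si](C)(C)C(C)(C)C)/C(C)=C/COc1cc(=O)oc2cccc(C)c12 | intermediate
14 | hydrogen peroxide | OO | starting material
15 | 2-methoxypropene | C=C(C)OC | starting material
16 | 2-methoxyprop-2-yl hydroperoxide | COC(C)(C)OO | intermediate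
17 | (6R)-methanesulfonate of 13 | C=C(C)[C@H](OS(C)(=O)=O)C[C@H](O[Si](C)(C)C(C)(C)C)/C(C)=C/COc1cc(=O)oc2cccc(C)c12 | intermediate
18 | 4-{[(2E,4S,6S)-4-(tert-butyldimethylsilyloxy)-6-[(2-methoxypropan-2-yl)peroxy]-3,7-dimethylocta-2,7-dien-1-yl]oxy}-5-methylcoumarin | C=C(C)[C@H](C[C@H](O[Si](C)(C)C(C)(C)C)/C(C)=C/COc1cc(=O)oc2cccc(C)c12)OOC(C)(C)OC | intermediate
19 | 4-{[(2E,4S,6S)-4-(tert-butyldimethylsilyloxy)-6-hydroperoxy-3,7-dimethylocta-2,7-dien-1-yl]oxy}-5-methylcoumarin | C=C(C)[C@H](C[C@H](O[Si](C)(C)C(C)(C)C)/C(C)=C/COc1cc(=O)oc2cccc(C)c12)OO | intermediate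
20 | 4-{[(2E,4S,6S)-6-hydroperoxy-4-hydroxy-3,7-dimethylocta-2,7-dien-1-yl]oxy}-5-methylcoumarin (CNP0307284.1) | C=C(C)[C@H](C[C@H](O)/C(C)=C/COc1cc(=O)oc2cccc(C)c12)OO | target

**Step count**
Total steps: 12. Longest linear sequence: 11 steps (steps 1–7 and 9–12, from 1 to 20); step 8 is a one-step side branch that supplies 16.

**Steps most likely to fail**

1. Step 10 (proposed new method), together with the labile mesylate made in step 9. The peroxide anion may attack the C8 methylene with allylic transposition, the mesylate may eliminate to the diene or ionise with loss of configuration, or it may decay before it is intercepted. The fallback uses known chemistry, sets out from enal 8 and gives up stereocontrol at C6. Asymmetric allylboration of 8 with (−)-Ipc2B(allyl) (Et2O, −78 °C, ethanolamine work-up; Si-face addition) should give 4-{[(2E,4S)-4-hydroxy-3-methylhepta-2,6-dien-1-yl]oxy}-5-methylcoumarin F1. Cross-metathesis of F1 with 2-methyl-2-butene (second-generation Grubbs catalyst, CH2Cl2, 40 °C) should give the 4-hydroxygeranyl ether 4-{[(2E,4S)-4-hydroxy-3,7-dimethylocta-2,6-dien-1-yl]oxy}-5-methylcoumarin F2. A Schenck ene reaction of F2 with singlet oxygen (O2, tetraphenylporphyrin, visible light, CH2Cl2, 0 °C) should oxidise the electron-rich C6=C7 alkene in preference to C2=C3, which is deactivated by two allylic oxygens. It is expected to give 20 together with its C6 epimer, the (4S,6R)-hydroperoxide F3, and the regioisomeric tertiary hydroperoxide 4-{[(2E,4S,5E)-7-hydroperoxy-4-hydroxy-3,7-dimethylocta-2,5-dien-1-yl]oxy}-5-methylcoumarin F4, from which 20 is separated by preparative HPLC. The fallback returns to the route at 20.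

2. Step 5. Facial discrimination in the methyl-ketone boron aldol may be low, and the enone may polymerise or suffer conjugate addition of the amine during enolisation. The fallback sets out from ketone 9. Silylation (TMSOTf, Et3N, Et2O, 0 °C) should give 3-methyl-2-(trimethylsilyloxy)buta-1,3-diene F5. F5 is then added to enal 8 in a Mukaiyama aldol promoted by SiCl4 and a catalytic chiral binaphthyldiamine-derived bisphosphoramide (CH2Cl2, −78 °C; aqueous KF/NaHCO3 work-up), the catalyst antipode being chosen for Si-face addition. This open-transition-state, Lewis-base-catalysed aldol returns to the route at 11.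

3. Step 7. Facial selectivity in the reduction may be poor, or conjugate reduction of the isopropenyl ketone may compete. The fallback sets out from 12. Luche reduction (NaBH4, CeCl3·7H2O, MeOH, −78 °C) should give 13 together with its (4S,6S)-epimer F6. The two are separated by chromatography, and F6 is recycled by oxidation back to 12 with Dess–Martin periodinane. The fallback returns to the route at 13.

**Further compounds**
F1 | step 10 | 4-{[(2E,4S)-4-hydroxy-3-methylhepta-2,6-dien-1-yl]oxy}-5-methylcoumarin | C=CC[C@H](O)/C(C)=C/COc1cc(=O)oc2cccc(C)c12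
F2 | step 10 | 4-{[(2E,4S)-4-hydroxy-3,7-dimethylocta-2,6-dien-1-yl]oxy}-5-methylcoumarin | CC(C)=CC[C@H](O)/C(C)=C/COc1cc(=O)oc2cccc(C)c12
F3 | step 10 | 4-{[(2E,4S,6R)-6-hydroperoxy-4-hydroxy-3,7-dimethylocta-2,7-dien-1-yl]oxy}-5-methylcoumarin | C=C(C)[C@@H](C[C@H](O)/C(C)=C/COc1cc(=O)oc2cccc(C)c12)OO
F4 | step 10 | 4-{[(2E,4S,5E)-7-hydroperoxy-4-hydroxy-3,7-dimethylocta-2,5-dien-1-yl]oxy}-5-methylcoumarin | CC(C)(OO)/C=C/[C@H](O)/C(C)=C/COc1cc(=O)oc2cccc(C)c12
F5 | step 5 | 3-methyl-2-(trimethylsilyloxy)buta-1,3-diene | C=C(C)C(=C)O[Si](C)(C)C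
F6 | step 7 | 4-{[(2E,4S,6S)-4-(tert-butyldimethylsilyloxy)-6-hydroxy-3,7-dimethylocta-2,7-dien-1-yl]oxy}-5-methylcoumarin | C=C(C)[C@@H](O)C[C@H](O[Si](C)(C)C(C)(C)C)/C(C)=C/COc1cc(=O)oc2cccc(C)c12
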